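What is left over in a flask tells you what has happened in it, so begin with the substrate still present at the last reading of the two earlier runs: 81% in north-west and 86% in west, both at 15.0 h.

in all of them: substrate 0.071 M; capture agent 0.0213 M

|  | solid reagent | remark | time |
|---|---|---|---|
| north-west | 1.2 equiv | run made earlier |  |
| west | 5 equiv | run made earlier |  |
| maple | 2.50 equiv |  | 25 h |
| ash | 2.50 equiv |  | 75 h |

| run | time / h | target / % | substrate / % | open intermediate / % | isomer of the product / % | side product / % |
|---|---|---|---|---|---|---|
| north-west | 1.33 | 3 | 100 | 4 | 2 | 3 |
| north-west | 2.00 | 0 | 98 | 2 | 0 | 3 |
| north-west | 3.00 | 2 | 97 | 0 | 0 | 1 |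
| north-west | 5.00 | 1 | 99 | 3 | 0 | 2 |
| north-west | 10.0 | 9 | 90 | 2 | 0 | 0 |
| north-west | 15.0 | 13 | 81 | 1 | 2 | 1 |
| west | 2.50 | 0 | 98 | 0 | 0 | 3 |
| west | 5.00 | 0 | 97 | 0 | 3 | 0 |
| west | 8.00 | 3 | 92 | 0 | 0 | 0 |
| west | 10.0 | 4 | 91 | 5 | 0 | 0 |
| west | 12.0 | 9 | 84 | 1 | 3 | 3 |
| west | 15.0 | 10 | 86 | 3 | 2 | 4 |

(each reading ± 2 percentage points)

- solid reagent is a solid; its amount is given per volume of the solution
- at the start none of the solid reagent is in solution

- which of these there is most of at the end, counted by the substrate in it, maple (side product / target / substrate / isomer of the product / open intermediate)
- which of these there is most of at the end, counted by the substrate in it, ash (side product / target / substrate / isomer of the product / open intermediate)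
- final amount of the leader among these, as a percentage of the substrate charged, in maple
- final amount of the leader among these, as a percentage of the substrate charged, in ash

Those two leftovers differ by 5 percentage points, and each reading scatters by 2 points. I therefore average the two runs and use the mean for maple and ash, whose 2.50 equiv of solid reagent lies between theirs.

Next, ask where the lost substrate went. All amounts here are fractions of the substrate charged, summed over the two runs at 15.0 h:

target found = 13% + 10% = 23.0%

substrate lost = 19.0% + 14.0% = 33.0%

ratio = 69.7%

This ratio, target found per substrate lost, is the target share, which chemists call selectivity. It is a reading and carries the scatter of the readings. Multiply it by the substrate lost and you have an estimate of the target, good for as long as the share holds.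

You still need the substrate itself. A first-order rate constant is a rate divided by the amount present. Between 5.00 h and 15.0 h the mean of the two runs gives:

k = 0.0160 /h

I assume this first-order loss holds onward, though these runs stop at 15.0 h. Starting from their mean at that time, my reckoning gives:

maple, 25 h: substrate 71.2%, target 20.1%

ash, 75 h: substrate 32.0%, target 47.4%

So I expect substrate to lead in maple and target to lead in ash.

The forecast names substrate at 67% for maple and target at 62% for ash, holding that “Almost all the loss appears as target”. Its ash figure is higher than mine.

The flask gives substrate at 68.3% in maple and target at 51.3% in ash, 11 points below the forecast.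

    open intermediate ⇌ isomer of the product (K = 3.10, k = 0.00961 /min)
    open intermediate ⇌ target (K = 13.1, k = 0.0271 /min)
    open intermediate + capture agent → trapped intermediate (k = 0.00749 /M/min)
    substrate + partner → open intermediate + released group (k = 0.0292 /M/min)
    solid reagent ⇌ partner, rate k5*(cs5 - [partner]) while solid is left; crystals form when [partner] > cs5 (solubility = 29.0 mM, k = 0.00113 /min)
    open intermediate → side product (k = 0.00112 /min)

Ash has lost 82.9% of its substrate, against my 68.0%, and its target share at the end is 61.8%, lower than the 69.7% read from the early runs; beside the target stand 13.4% of side product and 12.3% of isomer. Now read the same ash flask earlier, at 20 h. It holds 75.6% substrate, so 69.7% of the 24.4% lost gives 17.0% target, and the flask at that time holds 16.4%.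

Readings and results were generated by integration for an exercise; noise was put on by code.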